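## Structural features

1. The target 13 is a single aromatic ring, a 1H-pyrrole. It carries a methyl ester on C2 and an unbranched, saturated C21 (henicosyl) chain on C3, while N1, C4 and C5 bear only hydrogen (C27H49NO2).
2. Ring and chain are joined by one sp2–sp3 bond (C3–C1′), and ester and chain stand on neighbouring ring carbons.
3. There is no stereocentre and no stereogenic double bond, so no configuration has to be set or protected.
4. The fragile groups are the methyl ester (hydroxide, alkoxides other than methoxide) and the N–H pyrrole (strong acid, oxidants, electrophiles at C4 and C5). The chain is inert but makes every intermediate waxy and poorly soluble in cold polar media.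
5. The real difficulty is regiochemical. On a preformed pyrrole-2-carboxylate, electrophiles attack C4 and C5, radicals attack C5, and bases attack N1 or C5, so C3 is the least accessible position, and N1, C4 and C5 must stay free.
6. A smaller difficulty is the odd chain length, because the cheap fatty feedstocks are even-numbered (C22).
7. The key step exploits the unsubstituted C4–C5 edge next to N1–H together with the C2=C3 enamine-ester unit. Read as a dehydrated 1,4-imino-aldehyde (C2=N1, C5=O), the ring has a C3–C4 bond between two donor α-carbons. With one oxygen placed between N1 and C5, the atoms C3, C2, N1, C5 and C4 form the six-atom array of an O-vinyl oxime tautomer.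
8. In this reading C1 of a docosyl unit becomes ring atom C3, so the C21 chain comes from a C22 feedstock without loss of carbon.

## Logic of the disconnections

Pyrrole numbering (N1, C2–C5) is kept for the corresponding atoms of all precursors.

**13 ⇒ 9 (through 12, 11 and 10).**
- Bonds cut: C3–C4 and N1–C5, with an oxygen atom placed between N1 and C5.
- Reason: C3–C4 is the one ring bond that joins two carbons of like (donor) polarity. In 11, C3 is α to the C2 imine and C4 is α to the C5 aldehyde, so no simple polar pairing makes this bond. In 10 the N1–O bond holds both carbons at the ends of a 1,5-diene array and is spent as an internal oxidant.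
- Gain: an aromatic heterocycle with a difficult 2,3-pattern becomes an acyclic oxime ether whose substitution pattern is fixed by its constitution.
- Demand: 9 must reach its tautomer 10, and 9 must be made without strong base, because the ester is carried from the start.
- In one sentence, the pyrrole arises by thermal [3,3] shift and cyclodehydration of 9, set free in the flask from 8. This sentence fits neither a coupling at C3–C1′ nor a polar [3+2] ring synthesis.

**9 ⇒ 8.**
- Bonds cut: the C4=C5 π bond is masked by restoring C4–S (a sulfinyl group on C4) and C5–H.
- Reason: a parent vinyl group is hard to place on an oxime oxygen under ester-compatible conditions, whereas the saturated tether is robust. The tether releases the alkene under neutral thermal conditions, at a temperature at which 9 already rearranges.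
- Gain: unmasking and key step become one operation, and 9 need not be handled.
- Demand: the elimination must have one direction only. This is met because C5 carries the only β-hydrogens.

**8 ⇒ 7.**
- Bond cut: S–O.
- Reason: the lower oxidation level at sulfur is nucleophile-tolerant and makes the tether available as a simple alkylating agent.
- Gain: the sulfinyl tether need not be made on its own; it comes from the sulfide formed in the preceding alkylation.
- Demand: oxidation must stop after one oxygen transfer.

**7 ⇒ 5 + 6.**
- Bond cut: O–C5.
- Reason and gain: this separates the C4–C5 two-carbon unit (6) from the part that holds N1, C2, C3, the ester and the chain (5).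
- Demand: alkylation at oxygen and not at nitrogen.

**5 ⇒ 3 (through 4).**
- Bonds cut: C2=N1, with an acetyl group restored on C2.
- Reason: the acetyl group makes C2 a soft carbon nucleophile for both the chain (previous step) and the nitrogen electrophile, and it leaves by itself once C2 is quaternary.
- Gain: N1 is introduced at the correct oxidation level (N–O) in one step.
- Demand: cleavage must take the acetyl group and not the ester.

**3 ⇒ 1 + 2.**
- Bond cut: C2–C3.
- Reason: this is a matched enolate/primary-halide pair, and C1 of the chain of 2 is the future ring atom C3.
- Gain: two commodity compounds.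
- Demand: monoalkylation.

## Other disconnections considered

**Alternative 1:** (the first that comes to mind)
- Cut: the ring–chain bond C3–C1′.
- Forward key step: Sonogashira coupling of methyl 3-bromo-1H-pyrrole-2-carboxylate A1 with henicos-1-yne A2 gives methyl 3-(henicos-1-yn-1-yl)-1H-pyrrole-2-carboxylate A3, which is hydrogenated to 13. A B-alkyl Suzuki or Negishi coupling is the same cut.
- Grounds for preferring the chosen plan:
  - The cut does not solve the regiochemical problem but moves it into A1. Direct halogenation cannot give A1, since electrophiles go to C4/C5.
  - A2 is an odd-numbered C21 alkyne that must itself be assembled.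
  - Oxidative addition into an electron-rich bromopyrrole beside a free N–H is expected to be slow, so an N-protection/deprotection pair is likely.
  - With both partners counted, the route should be longer than five steps, and it needs a noble metal and a protecting group. The chosen plan needs neither.

**Alternative 2:**
- Cut: C2–C3 and C4–C5.
- Forward key step: Barton–Zard [3+2] condensation of (E)-1-nitrotricos-1-ene A4 with methyl isocyanoacetate A5 gives 13 directly.
- Grounds for preferring the chosen plan:
  - The plan is short, since A4 would take about three operations from 2. However, it is the textbook ring synthesis for this substitution pattern and so fails the first test.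
  - On mechanism, A4 is an unbranched 1-nitroalkene with acidic γ-hydrogens. Under the amidine base that the condensation needs, deconjugation and nitronate-initiated oligomerisation compete with the wanted Michael addition.
  - The chosen plan has a similar length and uses only storable, closed-shell intermediates. It forms its difficult bond intramolecularly, so no bimolecular side path can compete at that stage.

**Alternative 3:**
- Cut: N1–C5 and C2–C3, a plausible copy of a biosynthesis from glycine and a β-oxo fatty aldehyde.
- Forward key step: aza-Michael addition of glycine methyl ester A6 to tetracos-1-yn-3-one A7 gives methyl N-[(1Z)-3-oxotetracos-1-en-1-yl]glycinate A8. Base then closes A8 by intramolecular Knoevenagel condensation to 13.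
- Grounds for preferring the chosen plan:
  - In A8 the ketone is a vinylogous amide with a poorly electrophilic carbonyl carbon.
  - Base removes N–H before the weakly acidic glycine CH2, which deactivates the carbonyl further.
  - The nucleophilic enaminone α-carbon can close on the glycine ester instead (also 5-exo-trig), which would leave the chain carbonyl outside the ring. The substrate therefore does not secure the constitution of the product.
  - The usual cure, an N-sulfonyl group with later elimination, adds steps. In the chosen key step every open pathway converges on 13.

Key step: step 5

Remark on the chemistry: the target has no stereogenic element, so the request for a single enantiomer is met by the achiral compound itself. The C=N geometry of 5, 7, 8 and 9 is drawn E (O anti to the ester). It is lost in 10, so either isomer or a mixture serves.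

## Steps

Step 1
Reactants: 1 methyl acetoacetate; 2 1-bromodocosane
Product: 3 methyl 2-acetyltetracosanoate (racemic)
Conditions: 1 (1.5 equiv), K2CO3, KI (cat.), DMF, 70 °C
Reagents that add atoms: none
Why: Acetoacetic ester alkylation, an SN2 reaction of the stabilised enolate on a primary bromide with iodide catalysis; the excess of 1 suppresses dialkylation and warm DMF keeps the waxy bromide in solution. The new C2 stereocentre is racemic and labile and is erased in step 2.

Step 2
Reactants: 3 methyl 2-acetyltetracosanoate
Product: 5 methyl (2E)-2-(hydroxyimino)tetracosanoate, via methyl 2-acetyl-2-nitrosotetracosanoate 4 (not isolated)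
Conditions: isopentyl nitrite, NaOMe, MeOH–THF, 0 °C → rt; then aq. HCl
Reagents that add atoms: isopentyl nitrite, CC(C)CCON=O
Why: Nitrosative deacylation of a 2-alkylacetoacetate (the oxime counterpart of the Japp–Klingemann cleavage): the enolate is C-nitrosated to 4, which has no α-hydrogen, so methoxide adds to the more electrophilic ketone carbonyl and retro-Claisen cleavage expels the oximate. Methoxide matches the ester, and the E isomer is expected as the more stable one.

Step 3
Reactants: 5 methyl (2E)-2-(hydroxyimino)tetracosanoate; 6 2-chloroethyl phenyl sulfide
Product: 7 methyl (2E)-2-{[2-(phenylsulfanyl)ethoxy]imino}tetracosanoate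
Conditions: K2CO3, NaI (cat.), DMF, 50 °C
Reagents that add atoms: none
Why: Williamson-type O-alkylation of an oximate; acceptor-substituted oximates of this kind alkylate at oxygen, and 6 is activated by the neighbouring sulfur and by iodide exchange. K2CO3 is too weak to harm the ester.

Step 4
Reactants: 7 methyl (2E)-2-{[2-(phenylsulfanyl)ethoxy]imino}tetracosanoate
Product: 8 methyl (2E)-2-{[2-(phenylsulfinyl)ethoxy]imino}tetracosanoate (racemic at sulfur)
Conditions: mCPBA (1.0 equiv), CH2Cl2, −20 → 0 °C
Reagents that add atoms: mCPBA, O=C(OO)c1cccc(Cl)c1
Why: Chemoselective sulfide-to-sulfoxide oxidation with one equivalent of peracid; the thioether is by far the most nucleophilic site and the electron-poor C=N–O unit is inert. The sulfur stereocentre is formed racemic and is lost in step 5.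

Step 5
Reactants: 8 methyl (2E)-2-{[2-(phenylsulfinyl)ethoxy]imino}tetracosanoate
Product: 13 methyl 3-henicosyl-1H-pyrrole-2-carboxylate, via O-vinyl oxime 9 (not isolated), via N-vinyloxy enamine 10 (not isolated), via imino aldehyde 11 (not isolated), via hydroxypyrroline 12 (not isolated)
Conditions: CaCO3, 1,2-dichlorobenzene, 165 °C, argon
Reagents that add atoms: none
Why: Thermal syn-elimination of the sulfoxide, whose only β-hydrogens are those of the OCH2 group (C5), should release benzenesulfenic acid and 9, as in the known tandem sulfoxide elimination–Claisen rearrangement of 2-(phenylsulfinyl)ethyl ethers. Compound 9 tautomerises to 10; this can occur only towards C3, because the other substituent on C2 is the ester, and it is helped by the acrylate conjugation gained in the dehydroamino ester 10. Compound 10 holds the array C3=C2–N1–O–C5=C4 and undergoes a 3-aza-4-oxa-Cope [3,3] shift that trades the weak N–O bond for the C3–C4 bond and a C5=O bond, so two donor carbons are joined without an external oxidant to give 11. The N–H imine of 11 adds to the aldehyde (5-exo-trig, N1–C5) to give 12, and loss of water with a proton shift gives aromatic 13, which makes the sequence irreversible. The closest known reaction types are the Trofimov pyrrole synthesis and the thermal rearrangement of isolated O-vinyl ketoximes followed by Paal–Knorr closure. No stereocentre survives, since C3 of 11 and the two sp3 ring centres of 12 are transient and are erased on aromatisation. The selectivity needed is the 2,3-pattern with free N1, C4 and C5, and the substrate secures it because the vinyl unit is unsubstituted, so that even a competing [1,3] O-to-N shift followed by enamine–aldehyde condensation would converge on 13. CaCO3 takes up adventitious acid, and the ester-deactivated ring of 13 should resist attack by sulfur electrophiles.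

## Compound list

1 | methyl acetoacetate | CC(=O)CC(=O)OC | starting material
2 | 1-bromodocosane | CCCCCCCCCCCCCCCCCCCCCCBr | starting material
3 | methyl 2-acetyltetracosanoate (racemic) | CCCCCCCCCCCCCCCCCCCCCCC(C(C)=O)C(=O)OC | intermediate
4 | methyl 2-acetyl-2-nitrosotetracosanoate (racemic, not isolated) | CCCCCCCCCCCCCCCCCCCCCCC(N=O)(C(C)=O)C(=O)OC | intermediate
5 | methyl (2E)-2-(hydroxyimino)tetracosanoate | COC(=O)/C(=N/O)CCCCCCCCCCCCCCCCCCCCCC | intermediate
6 | 2-chloroethyl phenyl sulfide | ClCCSc1ccccc1 | starting material
7 | methyl (2E)-2-{[2-(phenylsulfanyl)ethoxy]imino}tetracosanoate | COC(=O)/C(=N/OCCSc1ccccc1)CCCCCCCCCCCCCCCCCCCCCC | intermediate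
8 | methyl (2E)-2-{[2-(phenylsulfinyl)ethoxy]imino}tetracosanoate (racemic at sulfur) | COC(=O)/C(=N/OCCS(=O)c1ccccc1)CCCCCCCCCCCCCCCCCCCCCC | intermediate
9 | methyl (2E)-2-[(ethenyloxy)imino]tetracosanoate (not isolated) | COC(=O)/C(=N/OC=C)CCCCCCCCCCCCCCCCCCCCCC | intermediate
10 | methyl (2Z)-2-[(ethenyloxy)amino]tetracos-2-enoate (not isolated) | CCCCCCCCCCCCCCCCCCCCC/C=C(/C(=O)OC)NOC=C | intermediate
11 | methyl 2-imino-3-(2-oxoethyl)tetracosanoate (racemic, not isolated) | CCCCCCCCCCCCCCCCCCCCCC(CC=O)C(=N)C(=O)OC | intermediate
12 | methyl 4-henicosyl-2-hydroxy-3,4-dihydro-2H-pyrrole-5-carboxylate (mixture of diastereomers, not isolated) | CCCCCCCCCCCCCCCCCCCCCC1CC(O)N=C1C(=O)OC | intermediate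
13 | methyl 3-henicosyl-1H-pyrrole-2-carboxylate | CCCCCCCCCCCCCCCCCCCCCc1cc[nH]c1C(=O)OC | target

## Step count and least certain steps

Total step count: 5. Longest linear sequence: 5 steps (1 or 2 → 13).

**Step 5 (key step).**
- What may go wrong: the proton shift 9 → 10 may be too slow under neutral conditions. Re-addition of sulfenic acid to the vinyl ether, hydrolysis of the vinyl ether by the water released, or N–O homolysis could then take over.
- A second danger is electrophilic sulfenylation of the new ring at C4 or C5 by species derived from the sulfenic acid.
- Fallback: this gives up the sigmatropic plan for the polar [3+2] ring synthesis of Alternative 2, in a variant that avoids handling the nitroalkene A4. It sets out from 2 and comes back at 13. Kornblum oxidation of 2 (DMSO, NaHCO3, heat) should give docosanal F1. Henry addition of nitromethane should give 1-nitrotricosan-2-ol F2, and acetylation should give 1-nitrotricosan-2-yl acetate F3. Treatment of F3 with methyl isocyanoacetate A5 and two equivalents of DBU (elimination in the flask, then Barton–Zard condensation) should give 13.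

**Step 2.**
- What may go wrong: the cleavage may run in the wrong direction (loss of the methoxycarbonyl group in place of the acetyl group). Methoxide may also deacetylate 3 before nitrosation, or the hindered, poorly soluble enolate may be nitrosated only in part at 0 °C.
- Fallback: this builds C2 as a ketone and introduces nitrogen by condensation. It sets out from 2 and comes back at 5. Magnesium in THF should convert 2 into docosylmagnesium bromide F4. Inverse addition of F4 to excess dimethyl oxalate at low temperature should give methyl 2-oxotetracosanoate F5. Hydroxylamine hydrochloride with sodium acetate in methanol should then give 5.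

**Step 3.**
- What may go wrong: alkylation may occur at nitrogen in place of oxygen, or the chloride may be lost by base-induced elimination or hydrolysis before it meets the oximate.
- Fallback: this forms the O–C5 bond before the C=N bond, so N-alkylation cannot occur. It sets out from 6 and comes back at 7. Alkylation of N-hydroxyphthalimide with 6 (K2CO3, DMF) should give 2-[2-(phenylsulfanyl)ethoxy]isoindoline-1,3-dione F6. Hydrazinolysis should give O-[2-(phenylsulfanyl)ethyl]hydroxylamine F7. Condensation of F7 with the keto ester F5 (made as in the fallback to step 2) should give 7.

**Step 4.**
- What may go wrong: sulfur may be over-oxidised to the S,S-dioxide level, from which no syn-elimination is possible. Precipitation of the waxy substrate in the cold, with a local excess of peracid, would favour this.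
- Fallback: this replaces the sulfur tether by a halide and the pyrolysis by an E2 elimination. It sets out from 5 and comes back at 9. Alkylation of 5 with excess 1,2-dibromoethane (K2CO3, DMF) should give methyl (2E)-2-[(2-bromoethoxy)imino]tetracosanoate F8. Brief treatment with KOt-Bu in THF at −20 °C should give 9, which is isolated. Heated alone in 1,2-dichlorobenzene, 9 should pass through 10, 11 and 12 to 13 in the absence of any sulfur species.

## Further compounds

F1 | step 5 | docosanal | CCCCCCCCCCCCCCCCCCCCCC=O
F2 | step 5 | 1-nitrotricosan-2-ol (racemic) | CCCCCCCCCCCCCCCCCCCCCC(O)C[N+](=O)[O-]
F3 | step 5 | 1-nitrotricosan-2-yl acetate (racemic) | CCCCCCCCCCCCCCCCCCCCCC(OC(C)=O)C[N+](=O)[O-]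
F4 | step 2 | docosylmagnesium bromide | CCCCCCCCCCCCCCCCCCCCCC[Mg]Br
F5 | step 2 | methyl 2-oxotetracosanoate | CCCCCCCCCCCCCCCCCCCCCCC(=O)C(=O)OC
F6 | step 3 | 2-[2-(phenylsulfanyl)ethoxy]isoindoline-1,3-dione | O=C1c2ccccc2C(=O)N1OCCSc1ccccc1
F7 | step 3 | O-[2-(phenylsulfanyl)ethyl]hydroxylamine | NOCCSc1ccccc1
F8 | step 4 | methyl (2E)-2-[(2-bromoethoxy)imino]tetracosanoate | COC(=O)/C(=N/OCCBr)CCCCCCCCCCCCCCCCCCCCCC
A1 | alternative 1 | methyl 3-bromo-1H-pyrrole-2-carboxylate | COC(=O)c1[nH]ccc1Br
A2 | alternative 1 | henicos-1-yne | C#CCCCCCCCCCCCCCCCCCCCC
A3 | alternative 1 | methyl 3-(henicos-1-yn-1-yl)-1H-pyrrole-2-carboxylate | CCCCCCCCCCCCCCCCCCCC#Cc1cc[nH]c1C(=O)OC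
A4 | alternative 2 | (E)-1-nitrotricos-1-ene | CCCCCCCCCCCCCCCCCCCCC/C=C/[N+](=O)[O-]
A5 | alternative 2 | methyl isocyanoacetate | [C-]#[N+]CC(=O)OC
A6 | alternative 3 | glycine methyl ester | COC(=O)CN
A7 | alternative 3 | tetracos-1-yn-3-one | CCCCCCCCCCCCCCCCCCCCCC(=O)C#C
A8 | alternative 3 | methyl N-[(1Z)-3-oxotetracos-1-en-1-yl]glycinate | C(/C(=O)CCCCCCCCCCCCCCCCCCCCC)=C/NCC(=O)OC
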